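Remark on the chemistry: the target is taken as 5-{7-[(2E)-3,7-dimethylocta-2,6-dien-1-yl]-6-hydroxy-1-benzofuran-2-yl}benzene-1,3-diol, an achiral compound. "Geranyl" always means the (2E)-3,7-dimethylocta-2,6-dien-1-yl group. Benzofuran numbering (O1, C2, C3, C3a, C4 to C7, C7a) is also used for the "future" positions of open-chain precursors. The structures of the key-step precursor 10 and product 12 were checked atom by atom against the target and need no correction. The one change made to the most obvious protecting-group plan is on ring A, which is masked as allyl ethers and not as acid-labile acetals; the reasons are under the disconnection 10 ⇒ 9.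

## Structural features

The target 13 is a 2-arylbenzofuran. Ring A (C3a, C4, C5, C6, C7, C7a) is fused through C3a–C7a to the furan ring (O1, C2, C3), and C2 carries ring B, a 3,5-dihydroxyphenyl group. Ring A is 1,2,3,4-tetrasubstituted: C6 bears a hydroxyl, C7 the geranyl chain, C7a the furan oxygen and C3a the furan carbon, so the geranyl CH2 lies between two oxygen-bearing carbons. There is no stereocentre; the only stereochemical element is the (E)-alkene C2′=C3′, which arrives with the geranyl unit and only has to be preserved. The fragile parts are the two trisubstituted alkenes and the benzylic–allylic C1′ methylene of the geranyl chain (chroman formation with the C6 hydroxyl under acid, chromene formation under hydride-abstracting oxidants), the three electron-rich phenols, and the electron-rich C2=C3 bond. Hydrogenolysis, strong Lewis acids and strong protic acids are therefore excluded from the late stages. The real difficulty is regiochemistry and chemoselectivity, not the carbon skeleton: the geranyl group must sit at C7 between the two oxygens, and the furan must be closed without touching that chain. The key step uses the fact that the C6 hydroxyl is para to C3a and O1 is ortho to it. Cleaving O1–C2 leaves a 2,4-dihydroxystilbene in which two-electron oxidation of the phenol makes the styryl carbon next to ring B (future C2) electrophilic, exactly where the oxygen on C7a can reach it through a five-membered transition state.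

## Logic of the disconnections

13 ⇒ 12. The two Si–O bonds on ring B are cut. Ring B must be masked during the oxidation, and the mask must come off without acid, hydrogen or a Lewis acid because of the geranyl chain and the electron-rich furan. Nothing is gained in skeleton, but the oxidation is confined to ring A. The forward step needs buffered fluoride so that the triphenoxide of 13 is never exposed to air.

12 ⇒ 10 (through 11). The O1–C2 bond is cut. Because the C6 hydroxyl is para to C3a, this opens the heterocycle to a stilbene with both ring A hydroxyls free, the oxidation pattern from which this family of 2-arylbenzofurans is thought to arise. The gain is the loss of the furan ring: what remains is two arenes joined by an alkene. The forward step needs a two-electron oxidant that goes through the stilbene and spares the geranyl CH2, the geranyl alkenes and the product phenol. Both ring A hydroxyls are left free on purpose: one is the nucleophile, the other is the handle for oxidation. A variant with the C6 oxygen masked is kept as the reserve.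

10 ⇒ 9. The two O–allyl bonds on ring A are cut. Ring A needs masks that survive the amide base of the olefination, are orthogonal to the ring B silyl ethers and come off at neutral pH. Acid-labile acetals fall short on two counts. First, the hydroxyl that is hydrogen-bonded to the formyl group in 3, and crowded by the geranyl chain, is reluctant to undergo acid-catalysed acetalization with a vinyl ether. Second, their removal would bring acid to a geranyl chain flanked by two phenols. Allyl ethers go on under basic conditions, where the chelated phenoxide reacts, and come off by palladium-catalysed allyl transfer. The demand on the forward step is that the amine, not the liberated resorcinol, captures the allyl fragment.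

9 ⇒ 4 + 8. The Cα=Cβ double bond (future C3=C2) is cut. This is the convergent disconnection: it divides the molecule into a ring A aldehyde and a ring B phosphonate of similar size. The forward olefination must be (E)-selective so that 9 and 10 are single, defined compounds, and its base must not attack aryl silyl ethers.

4 ⇒ 3 ⇒ 1 + 2. First the O–allyl bonds are cut, then the bond between the ring carbon flanked by the two oxygens (future C7) and C1′ of the chain. That carbon is the most nucleophilic position of the resorcinol dianion, and both pieces are commercial. The forward step must favour C- over O-alkylation and C3 over C5, and must displace bromide directly so that the (E)-alkene is retained; this is the least selective step of the route and has a regiocontrolled reserve.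

8 ⇒ 7 ⇒ 6 ⇒ 5. The C–P bond, then the C–Br bond, then the two aryl O–Si bonds are cut. This is standard functional-group interchange from a commercial benzylic alcohol. The only demand is that silylation in the step from 5 to 6 distinguishes the two phenols from the primary alcohol.

## Other disconnections considered

Alternative 1: The cut runs through ring A itself: C7–C7a, C5–C6 and C3a–C7a are broken. Ring A would be assembled from the diazo enynone A1 and the geranyl-substituted siloxyalkyne A2 by a Danheiser benzannulation.
- Forward key step: irradiation of A1 starts a Wolff rearrangement; [2+2] cycloaddition with A2, 4π ring opening, 6π ring closure and tautomerization on warming deliver the phenol A3, which carries the arylalkyne ortho to the new hydroxyl. A 5-endo-dig cycloisomerization (Cs2CO3 or CuI) would then give the benzofuran A4, and fluoride would give 13.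
- In its favour: the position of the geranyl group between the two oxygens follows from the polarity of the cycloaddition and cannot come out wrong. On this point it is better than the statistical C-alkylation of step 1. The C6 oxygen arrives already differentiated from O1. The furan is closed by a redox-neutral addition to an alkyne, so no oxidant meets the electron-rich phenol or the geranyl chain; here too it is superior to step 8.
- Against it: A1 combines a diazo ketone with a conjugated enyne chromophore and is sensitive to light and heat. A2 is a skipped enyne with an acidic propargylic–allylic CH2 and needs ynolate chemistry. Each takes several steps to make.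
- Comparison: on structure the alternative is stronger (complete regiocontrol in ring A). On mechanism it is a pericyclic cascade that is dependable in general but would run here next to a 1,4-enyne side chain able to interfere; the chosen closure is one ionic event. On step economy the chosen plan is ahead, because it buys ring A ready-made and reaches the target in nine steps.

Alternative 2: The cut is the C4=C5 bond of ring A, with the C6 phenol regarded as the enol of a ring A ketone. The precursor is the furan A5, which carries a vinyl group on the future C3a and a geranyl-substituted vinyl ketone chain on the future C7a.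
- Forward key step: second-generation Grubbs catalyst joins the two terminal alkenes, and enolization of the ring-closed product gives the phenol A6 directly.
- In its favour: the conditions are neutral, aromatization drives the reaction, and the geranyl position is fixed by construction, again better than step 1. A6 is the tert-butyldimethylsilyl analogue of 12, so the endgame is the same one-step fluoride deprotection; on that point the two plans are equal.
- Against it: A5 contains the two trisubstituted alkenes of the geranyl chain. The C2′=C3′ alkene is placed so that metathesis with the enone terminus would close a five-membered ring, and with the furan vinyl group a six-membered ring, in both cases cutting off the chain. The α-furyl ketone carries an acidic, racemization-prone CH (harmless for the product but inviting enolization and conjugate addition to the vinyl ketone). A5 also requires a 2,3,5-trisubstituted furan to be built first.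
- Comparison: on structure the alternative forms a ring A C=C bond, the chosen plan a furan C–O bond; both end at the same oxidation level. On mechanism the risk here is chemoselectivity among four alkenes, in the chosen plan chemoselectivity of a phenol oxidation; neither is free of doubt. On step economy the chosen plan is clearly shorter.

Alternative 3: The cut is the C2=C3 bond. The precursor A7 is an aryl ester in which the future C3 is a formyl carbon and the future C2 is the ester carbonyl carbon.
- Forward key step: low-valent titanium from TiCl3 and Zn couples the two carbonyl carbons with loss of both oxygens and gives the fully silylated benzofuran A8, which fluoride would convert into 13.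
- In its favour: A7 would be reached from 3 in two steps, because the hydroxyl para to the formyl group is silylated selectively and the chelated one is then aroylated. The sequence to 13 could therefore be as short as the chosen one or shorter; on step economy this alternative is the equal or the better. There is no alkene geometry to control and no oxidant, and low-valent titanium leaves isolated alkenes and electron-rich arenes alone.
- Against it: the coupling needs a large excess of the titanium reagent in boiling ether solvents. The Lewis-acidic titanium chlorides would meet three aryl silyl ethers and a geranyl chain next to one of them. An aryl ester is the less willing partner in such couplings and can lose its acyl group under reduction, and the aldehyde can dimerize intermolecularly unless the reaction is run dilute.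
- Comparison: on structure both plans start from 3 and share the regiochemical weakness of step 1, so they are equal there. On mechanism the alternative is reductive and heterogeneous, with forcing conditions at the decisive step; the chosen closure is a homogeneous, low-temperature oxidation with one equivalent of a mild reagent. The milder conditions at the decisive step are the reason for preferring the chosen plan.

Key step: step 8

## Route

Step 1
Reactants: 1 2,4-dihydroxybenzaldehyde; 2 geranyl bromide [(2E)-1-bromo-3,7-dimethylocta-2,6-diene]
Product: 3 3-geranyl-2,4-dihydroxybenzaldehyde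
Conditions: KOH (10% aq), 0 °C → rt; then dilute HCl
Reagents that add atoms: none
Why: C-alkylation of the resorcinol-type dianion in water, where hydrogen bonding to the phenoxide oxygens turns the ambident anion toward carbon; C3, between the two oxygens, is the most nucleophilic carbon, and direct SN2 displacement at the primary allylic bromide keeps the (E)-alkene. The O-geranyl and C5 isomers expected as by-products should be separable by chromatography.

Step 2
Reactants: 3 3-geranyl-2,4-dihydroxybenzaldehyde
Product: 4 3-geranyl-2,4-bis(prop-2-en-1-yloxy)benzaldehyde
Conditions: allyl bromide (3 equiv), K2CO3, DMF, 60 °C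
Reagents that add atoms: allyl bromide, C=CCBr
Why: Williamson ether synthesis; under basic conditions in DMF the hydrogen-bonded, crowded C2 hydroxyl is alkylated as its phenoxide, which acid-catalysed acetal formation would leave behind. Allyl ethers tolerate the amide base of step 6 and are removed later at neutral pH.

Step 3
Reactants: 5 3,5-dihydroxybenzyl alcohol
Product: 6 [3,5-bis(triisopropylsilyloxy)phenyl]methanol
Conditions: NaH (2.05 equiv), THF, 0 °C; then TIPSCl (2.05 equiv), 0 °C → rt
Reagents that add atoms: triisopropylsilyl chloride, CC(C)[Si](Cl)(C(C)C)C(C)C
Why: Phenoxide-selective O-silylation: two equivalents of NaH deprotonate only the two phenols, which are far more acidic than the benzylic alcohol, and the bulky silyl chloride reacts with the phenoxides but not with the neutral alcohol in the absence of a nucleophilic catalyst.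

Step 4
Reactants: 6 [3,5-bis(triisopropylsilyloxy)phenyl]methanol
Product: 7 1-(bromomethyl)-3,5-bis(triisopropylsilyloxy)benzene
Conditions: CBr4, PPh3, CH2Cl2, 0 °C
Reagents that add atoms: carbon tetrabromide, BrC(Br)(Br)Br
Why: Appel bromination of a primary benzylic alcohol under neutral conditions; aryl triisopropylsilyl ethers are inert to the phosphonium intermediates.

Step 5
Reactants: 7 1-(bromomethyl)-3,5-bis(triisopropylsilyloxy)benzene
Product: 8 diethyl {[3,5-bis(triisopropylsilyloxy)phenyl]methyl}phosphonate
Conditions: P(OEt)3 (neat), 130 °C
Reagents that add atoms: triethyl phosphite, CCOP(OCC)OCC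
Why: Michaelis–Arbuzov reaction of a reactive benzylic bromide; volatile bromoethane leaves the melt, and the hindered aryl silyl ethers withstand the heat in the absence of acid or nucleophile.

Step 6
Reactants: 8 diethyl {[3,5-bis(triisopropylsilyloxy)phenyl]methyl}phosphonate; 4 3-geranyl-2,4-bis(prop-2-en-1-yloxy)benzaldehyde
Product: 9 1-{(E)-2-[3,5-bis(triisopropylsilyloxy)phenyl]ethenyl}-3-geranyl-2,4-bis(prop-2-en-1-yloxy)benzene
Conditions: KN(SiMe3)2 (1.1 equiv), THF, −78 °C; then 4, −78 °C → rt
Reagents that add atoms: none
Why: Horner–Wadsworth–Emmons olefination; the benzylic phosphonate anion adds reversibly to the aldehyde and the adducts equilibrate toward the one that collapses to the (E)-stilbene. The hindered amide base deprotonates the phosphonate without attacking aryl silyl ethers, and the allyl ethers and the geranyl chain are inert.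

Step 7
Reactants: 9 1-{(E)-2-[3,5-bis(triisopropylsilyloxy)phenyl]ethenyl}-3-geranyl-2,4-bis(prop-2-en-1-yloxy)benzene
Product: 10 4-{(E)-2-[3,5-bis(triisopropylsilyloxy)phenyl]ethenyl}-2-geranylbenzene-1,3-diol
Conditions: Pd(PPh3)4 (5 mol%), morpholine (6 equiv), THF, rt, argon, dark
Reagents that add atoms: none
Why: Palladium-catalysed allyl transfer of the Tsuji–Trost type: zerovalent palladium ionizes each aryl allyl ether to a π-allyl complex and a phenoxide, and morpholine captures the allyl fragment irreversibly. The conditions are neutral and fluoride-free, so the geranyl chain between the two freed hydroxyls sees no acid and the ring B silyl ethers stay; the trisubstituted alkenes and the stilbene cannot form π-allyl complexes.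

Step 8
Reactants: 10 4-{(E)-2-[3,5-bis(triisopropylsilyloxy)phenyl]ethenyl}-2-geranylbenzene-1,3-diol
Product: 12 2-[3,5-bis(triisopropylsilyloxy)phenyl]-7-geranyl-1-benzofuran-6-ol, via quinone methide 11 (not isolated)
Conditions: PhI(OAc)2 (1.05 equiv, added slowly), MeCN–CH2Cl2, −30 → 0 °C, argon, dark
Reagents that add atoms: none
Why: Ligand exchange of the trivalent iodine reagent at the less hindered C1 hydroxyl of 10 (the future C6–OH, para to the styryl group) gives an aryloxy iodine species, and departure of iodobenzene and acetate is a two-electron oxidation that leaves a quinone-methide-type cation whose charge rests on the styryl carbon bonded to ring B. The neighbouring C3 hydroxyl (future O1) adds to that carbon and closes the furan ring; the closure is formally 5-endo-trig with respect to the stilbene double bond, but in effect it is the capture of a delocalized benzylic cation, an intramolecular oxa-conjugate addition to an extended para-quinone methide. The neutral 2H-benzofuran-6-one 11 so formed loses the doubly activated C2 proton and tautomerizes, which restores ring A and gives the aromatic furan of 12. The closest known reaction type is the oxidative cyclization of 2-hydroxystilbenes to 2-arylbenzofurans with PhI(OAc)2, together with the trapping of quinone methides generated from 4-hydroxystilbenes by the same oxidant. No stereocentre is set: the C2 centre of 11 is transient and the alkene geometry of 10 disappears in the cation. The step needs chemoselectivity for oxidation through the stilbene over oxidation at the geranyl CH2 (ortho-quinone methide, then chromene) or at C5, and it must not re-oxidize the phenol of 12. This is secured by the extended conjugation to ring B, the fast five-ring capture by the adjacent oxygen, a non-nucleophilic solvent, and one equivalent of oxidant added slowly at low temperature. Isolated trisubstituted alkenes and aryl silyl ethers are inert to PhI(OAc)2 under these conditions.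

Step 9
Reactants: 12 2-[3,5-bis(triisopropylsilyloxy)phenyl]-7-geranyl-1-benzofuran-6-ol
Product: 13 5-{7-[(2E)-3,7-dimethylocta-2,6-dien-1-yl]-6-hydroxy-1-benzofuran-2-yl}benzene-1,3-diol (the target)
Conditions: Bu4NF (2.5 equiv), AcOH (2.5 equiv), THF, 0 °C, argon
Reagents that add atoms: none
Why: Fluoride-induced cleavage of the two aryl silyl ethers, driven by the strength of the Si–F bond; the acetic acid buffer keeps the liberated phenols protonated so that the electron-rich triphenol is not air-oxidized, and neither the geranyl chain nor the furan reacts with fluoride.

## Compound list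

1 | 2,4-dihydroxybenzaldehyde | O=Cc1ccc(O)cc1O | starting material
2 | geranyl bromide, (2E)-1-bromo-3,7-dimethylocta-2,6-diene | CC(C)=CCC/C(C)=C/CBr | starting material
3 | 3-[(2E)-3,7-dimethylocta-2,6-dien-1-yl]-2,4-dihydroxybenzaldehyde | CC(C)=CCC/C(C)=C/Cc1c(O)ccc(C=O)c1O | intermediate
4 | 3-[(2E)-3,7-dimethylocta-2,6-dien-1-yl]-2,4-bis(prop-2-en-1-yloxy)benzaldehyde | CC(C)=CCC/C(C)=C/Cc1c(OCC=C)ccc(C=O)c1OCC=C | intermediate
5 | 3,5-dihydroxybenzyl alcohol | OCc1cc(O)cc(O)c1 | starting material
6 | [3,5-bis(triisopropylsilyloxy)phenyl]methanol | OCc1cc(O[Si](C(C)C)(C(C)C)C(C)C)cc(O[Si](C(C)C)(C(C)C)C(C)C)c1 | intermediate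
7 | 1-(bromomethyl)-3,5-bis(triisopropylsilyloxy)benzene | BrCc1cc(O[Si](C(C)C)(C(C)C)C(C)C)cc(O[Si](C(C)C)(C(C)C)C(C)C)c1 | intermediate
8 | diethyl {[3,5-bis(triisopropylsilyloxy)phenyl]methyl}phosphonate | CCOP(=O)(Cc1cc(O[Si](C(C)C)(C(C)C)C(C)C)cc(O[Si](C(C)C)(C(C)C)C(C)C)c1)OCC | intermediate
9 | 1-{(E)-2-[3,5-bis(triisopropylsilyloxy)phenyl]ethenyl}-3-[(2E)-3,7-dimethylocta-2,6-dien-1-yl]-2,4-bis(prop-2-en-1-yloxy)benzene | CC(C)=CCC/C(C)=C/Cc1c(OCC=C)ccc(/C=C/c2cc(O[Si](C(C)C)(C(C)C)C(C)C)cc(O[Si](C(C)C)(C(C)C)C(C)C)c2)c1OCC=C | intermediate
10 | 4-{(E)-2-[3,5-bis(triisopropylsilyloxy)phenyl]ethenyl}-2-[(2E)-3,7-dimethylocta-2,6-dien-1-yl]benzene-1,3-diol | CC(C)=CCC/C(C)=C/Cc1c(O)ccc(/C=C/c2cc(O[Si](C(C)C)(C(C)C)C(C)C)cc(O[Si](C(C)C)(C(C)C)C(C)C)c2)c1O | intermediate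
11 | 2-[3,5-bis(triisopropylsilyloxy)phenyl]-7-[(2E)-3,7-dimethylocta-2,6-dien-1-yl]-1-benzofuran-6(2H)-one (quinone methide, C2 racemic and transient) | CC(C)=CCC/C(C)=C/CC1=C2OC(c3cc(O[Si](C(C)C)(C(C)C)C(C)C)cc(O[Si](C(C)C)(C(C)C)C(C)C)c3)C=C2C=CC1=O | intermediate
12 | 2-[3,5-bis(triisopropylsilyloxy)phenyl]-7-[(2E)-3,7-dimethylocta-2,6-dien-1-yl]-1-benzofuran-6-ol | CC(C)=CCC/C(C)=C/Cc1c(O)ccc2cc(-c3cc(O[Si](C(C)C)(C(C)C)C(C)C)cc(O[Si](C(C)C)(C(C)C)C(C)C)c3)oc12 | intermediate
13 | 5-{7-[(2E)-3,7-dimethylocta-2,6-dien-1-yl]-6-hydroxy-1-benzofuran-2-yl}benzene-1,3-diol | CC(C)=CCC/C(C)=C/Cc1c(O)ccc2cc(-c3cc(O)cc(O)c3)oc12 | target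

## Step count and least certain steps

Total: 9 steps. Longest linear sequence: 7 steps (5 → 6 → 7 → 8 → 9 → 10 → 12 → 13, steps 3 to 9); the ring A branch from 1 is 6 steps.

**Step 8 (key step).** What may go wrong:
- oxidation at the geranyl methylene, which would lead by way of an ortho-quinone methide to electrocyclization onto the chain;
- capture of the cation by acetate in place of the ring oxygen;
- re-oxidation of the product phenol, which would consume 12 as it forms.

Fallback: the para hydroxyl is masked, so the ring closure no longer runs through phenol oxidation at C6 and the product carries no free phenol. Setting out from 10, the less hindered C1 hydroxyl would be silylated selectively (TIPSCl, imidazole, DMF, 0 °C) to give 6-{(E)-2-[3,5-bis(triisopropylsilyloxy)phenyl]ethenyl}-2-geranyl-3-(triisopropylsilyloxy)phenol F1. F1 is a plain 2-hydroxystilbene of the kind for which cyclization with PhI(OAc)2 in MeCN at room temperature is established (activation of the alkene by trivalent iodine, attack of the phenol, loss of iodobenzene). It should give 2-[3,5-bis(triisopropylsilyloxy)phenyl]-7-geranyl-6-(triisopropylsilyloxy)-1-benzofuran F2. Buffered Bu4NF then removes all three silyl groups, and the route is rejoined at 13.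

**Step 1.** What may go wrong: poor discrimination between C- and O-alkylation and between C3 and C5, together with double alkylation, so that little of the wanted isomer is formed and its separation is laborious.

Fallback: regiocontrol by directed ortho-metalation, setting out from 2 and resorcinol. Resorcinol would be converted (MOMCl, NaH, DMF) into 1,3-bis(methoxymethoxy)benzene F3. Lithiation between the two acetal oxygens (n-BuLi, THF, 0 °C), then CuI and 2, would give 2-geranyl-1,3-bis(methoxymethoxy)benzene F4. A second directed lithiation (n-BuLi, TMEDA, THF, 0 °C) and quenching with DMF would give 3-geranyl-2,4-bis(methoxymethoxy)benzaldehyde F5. HCl in MeOH at room temperature then removes both acetals; this is tolerable at this stage because the formyl group lowers the nucleophilicity of the phenolic oxygens toward the chain. The route is rejoined at 3.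

**Step 3.** What may go wrong: incomplete chemoselectivity, that is silylation of the benzylic hydroxyl or silyl transfer between oxygens, leaving a mixture of partly and wrongly silylated material.

Fallback: exhaustive silylation followed by selective unmasking, setting out from 5. TIPSCl (3.5 equiv) and imidazole in DMF would give triisopropyl{[3,5-bis(triisopropylsilyloxy)phenyl]methoxy}silane F6. Dilute aqueous HCl in EtOH–THF would then cleave the alkyl silyl ether, since alkyl silyl ethers hydrolyse under acid much faster than aryl silyl ethers. The route is rejoined at 6.

**Step 7.** What may go wrong: capture of the π-allyl palladium intermediate by a ring carbon of the liberated, electron-rich resorcinol in place of the amine (C-allylation), and photo-isomerization or air oxidation of the free hydroxystilbene during isolation.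

Fallback: acetal protection in place of allyl protection, setting out from 3. MOMCl and NaH in DMF would give 3-geranyl-2,4-bis(methoxymethoxy)benzaldehyde F5, the same compound as in the fallback to step 1. Olefination with 8 under the conditions of step 6 would give 1-{(E)-2-[3,5-bis(triisopropylsilyloxy)phenyl]ethenyl}-3-geranyl-2,4-bis(methoxymethoxy)benzene F7. Brief treatment with HCl in MeOH at room temperature, which leaves aryl triisopropylsilyl ethers intact, would free the two hydroxyls. The route is rejoined at 10, which would be used in step 8 without storage.

## Further compounds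

F1 | step 8 | 6-{(E)-2-[3,5-bis(triisopropylsilyloxy)phenyl]ethenyl}-2-[(2E)-3,7-dimethylocta-2,6-dien-1-yl]-3-(triisopropylsilyloxy)phenol | CC(C)=CCC/C(C)=C/Cc1c(O[Si](C(C)C)(C(C)C)C(C)C)ccc(/C=C/c2cc(O[Si](C(C)C)(C(C)C)C(C)C)cc(O[Si](C(C)C)(C(C)C)C(C)C)c2)c1O
F2 | step 8 | 2-[3,5-bis(triisopropylsilyloxy)phenyl]-7-[(2E)-3,7-dimethylocta-2,6-dien-1-yl]-6-(triisopropylsilyloxy)-1-benzofuran | CC(C)=CCC/C(C)=C/Cc1c(O[Si](C(C)C)(C(C)C)C(C)C)ccc2cc(-c3cc(O[Si](C(C)C)(C(C)C)C(C)C)cc(O[Si](C(C)C)(C(C)C)C(C)C)c3)oc12
F3 | step 1 | 1,3-bis(methoxymethoxy)benzene | COCOc1cccc(OCOC)c1
F4 | step 1 | 2-[(2E)-3,7-dimethylocta-2,6-dien-1-yl]-1,3-bis(methoxymethoxy)benzene | CC(C)=CCC/C(C)=C/Cc1c(OCOC)cccc1OCOC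
F5 | step 1 | 3-[(2E)-3,7-dimethylocta-2,6-dien-1-yl]-2,4-bis(methoxymethoxy)benzaldehyde | CC(C)=CCC/C(C)=C/Cc1c(OCOC)ccc(C=O)c1OCOC
F6 | step 3 | triisopropyl{[3,5-bis(triisopropylsilyloxy)phenyl]methoxy}silane | CC(C)[Si](OCc1cc(O[Si](C(C)C)(C(C)C)C(C)C)cc(O[Si](C(C)C)(C(C)C)C(C)C)c1)(C(C)C)C(C)C
F7 | step 7 | 1-{(E)-2-[3,5-bis(triisopropylsilyloxy)phenyl]ethenyl}-3-[(2E)-3,7-dimethylocta-2,6-dien-1-yl]-2,4-bis(methoxymethoxy)benzene | CC(C)=CCC/C(C)=C/Cc1c(OCOC)ccc(/C=C/c2cc(O[Si](C(C)C)(C(C)C)C(C)C)cc(O[Si](C(C)C)(C(C)C)C(C)C)c2)c1OCOC
A1 | alternative 1 | (3E)-6-[3,5-bis(tert-butyldimethylsilyloxy)phenyl]-1-diazohex-3-en-5-yn-2-one | [N-]=[N+]=CC(=O)/C=C/C#Cc1cc(O[Si](C)(C)C(C)(C)C)cc(O[Si](C)(C)C(C)(C)C)c1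
A2 | alternative 1 | {[(4E)-5,9-dimethyldeca-4,8-dien-1-yn-1-yl]oxy}triisopropylsilane | CC(C)=CCC/C(C)=C/CC#CO[Si](C(C)C)(C(C)C)C(C)C
A3 | alternative 1 | 6-{[3,5-bis(tert-butyldimethylsilyloxy)phenyl]ethynyl}-2-[(2E)-3,7-dimethylocta-2,6-dien-1-yl]-3-(triisopropylsilyloxy)phenol | CC(C)=CCC/C(C)=C/Cc1c(O[Si](C(C)C)(C(C)C)C(C)C)ccc(C#Cc2cc(O[Si](C)(C)C(C)(C)C)cc(O[Si](C)(C)C(C)(C)C)c2)c1O
A4 | alternative 1 | 2-[3,5-bis(tert-butyldimethylsilyloxy)phenyl]-7-[(2E)-3,7-dimethylocta-2,6-dien-1-yl]-6-(triisopropylsilyloxy)-1-benzofuran | CC(C)=CCC/C(C)=C/Cc1c(O[Si](C(C)C)(C(C)C)C(C)C)ccc2cc(-c3cc(O[Si](C)(C)C(C)(C)C)cc(O[Si](C)(C)C(C)(C)C)c3)oc12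
A5 | alternative 2 | (6E)-4-{5-[3,5-bis(tert-butyldimethylsilyloxy)phenyl]-3-ethenylfuran-2-yl}-7,11-dimethyldodeca-1,6,10-trien-3-one | C=CC(=O)C(C/C=C(\C)CCC=C(C)C)c1oc(-c2cc(O[Si](C)(C)C(C)(C)C)cc(O[Si](C)(C)C(C)(C)C)c2)cc1C=C
A6 | alternative 2 | 2-[3,5-bis(tert-butyldimethylsilyloxy)phenyl]-7-[(2E)-3,7-dimethylocta-2,6-dien-1-yl]-1-benzofuran-6-ol | CC(C)=CCC/C(C)=C/Cc1c(O)ccc2cc(-c3cc(O[Si](C)(C)C(C)(C)C)cc(O[Si](C)(C)C(C)(C)C)c3)oc12
A7 | alternative 3 | 6-formyl-2-[(2E)-3,7-dimethylocta-2,6-dien-1-yl]-3-(triisopropylsilyloxy)phenyl 3,5-bis(triisopropylsilyloxy)benzoate | CC(C)=CCC/C(C)=C/Cc1c(O[Si](C(C)C)(C(C)C)C(C)C)ccc(C=O)c1OC(=O)c1cc(O[Si](C(C)C)(C(C)C)C(C)C)cc(O[Si](C(C)C)(C(C)C)C(C)C)c1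
A8 | alternative 3 | 2-[3,5-bis(triisopropylsilyloxy)phenyl]-7-[(2E)-3,7-dimethylocta-2,6-dien-1-yl]-6-(triisopropylsilyloxy)-1-benzofuran | CC(C)=CCC/C(C)=C/Cc1c(O[Si](C(C)C)(C(C)C)C(C)C)ccc2cc(-c3cc(O[Si](C(C)C)(C(C)C)C(C)C)cc(O[Si](C(C)C)(C(C)C)C(C)C)c3)oc12
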